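Cuts (chromanone numbering of the target): the C8–CH2 bond of the prenyl group (back to an O5 prenyl ether), O1–C2 and C4–C4a of the pyranone (back to a tigloyl ketone, then to the arene), and last the aryl C6–CH bond of the hexanoic acid chain.
Enabling feature: aromatic C6, the benzylic CH that carries the propyl group, its CH2, the carboxyl carbon, O5 and aromatic C5 are the six atoms of a latent oxygen ring; closed, it is a 4-propylchroman-2-ol (lactol) or chroman-2-one (lactone) fused to the benzene ring.
Forward: 3,5-dimethoxyphenol and (E)-hex-2-enal give this lactol ring and the C6–CH bond in step 1; oxidation to the lactone keeps O5 masked while C-tigloylation, chelation-directed demethylation and oxa-Michael closure add the pyranone ring at C4a and O1.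
Opening the lactone to an allyl ester then frees O5 for O-prenylation, a Claisen–Cope shift carries the prenyl group to C8, and deallylation releases the acid.
Stereochemistry: the benzylic centre (R) comes from the (S)-diphenylprolinol silyl ether catalyst in step 1; C2 (S) comes from quinidine in the oxa-Michael step and C3 (S) from equilibration to the trans-diequatorial pyranone.

Key step: step 1

Remark: the phenol is taken as the dimethyl ether, 3,5-dimethoxyphenol, because its two carbons ortho to the single hydroxyl are equivalent and the lactol product is no longer a phenol; the methoxy group that must become the pyranone oxygen is unmasked in step 4 by the neighbouring ketone. Locants are those of the compound named on the same line (chroman for 4 to 8, pyrano[2,3-f]chromene for 9 and 10, chroman-4-one for 11 to 16).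

Step 1
Reactants: 1 3,5-dimethoxyphenol; 2 (E)-hex-2-enal
Product: 4 (4R)-5,7-dimethoxy-4-propylchroman-2-ol, via hydroxy aldehyde 3 (not isolated)
Conditions: (S)-2-[diphenyl(trimethylsilyloxy)methyl]pyrrolidine (20 mol %), PhCO2H (20 mol %), toluene, 0 °C to rt
Reagents that add atoms: none
Why: The secondary amine condenses with 2 to an (E)-configured, s-trans iminium ion whose beta carbon is attacked by phenol 1 (hydrogen-bonded or partly deprotonated) through a ring carbon ortho to the hydroxyl, and rearomatisation, enamine protonation and hydrolysis release aldehyde 3 and the catalyst. The closest known reaction type is the diarylprolinol silyl ether catalysed Friedel–Crafts alkylation–hemiacetalisation cascade of naphthols and other electron-rich phenols with enals. The only ring formed, the oxygen ring of the chroman-2-ol, closes by 6-exo-trig addition of the ortho hydroxyl to the aldehyde carbonyl, which also withdraws the aldehyde from further iminium or enamine chemistry. The one stereocentre of consequence (C4 of the chroman, later the benzylic carbon of the acid chain) is set by the catalyst, whose diphenyl(trimethylsilyloxy)methyl group covers one face of the iminium ion, so that addition to the open face of the (E)-enal with the (S)-configured catalyst should give 4R, while the anomeric centre is left as a mixture and is erased in step 2. Site selectivity is needed between the two carbons ortho to the hydroxyl and the carbon para to it: the ortho carbons are equivalent by the symmetry of 1, so one lactol results whichever reacts, and the para carbon lies between two methoxy groups and cannot be reached with help from the hydroxyl. A second alkylation should not follow because 4 is an aryl ether and no longer a phenol.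

Step 2
Reactants: 4 (4R)-5,7-dimethoxy-4-propylchroman-2-ol
Product: 5 (4R)-5,7-dimethoxy-4-propylchroman-2-one
Conditions: TEMPO (10 mol %), PhI(OAc)2, CH2Cl2, rt
Reagents that add atoms: none
Why: Oxoammonium (TEMPO/PhI(OAc)2) oxidation turns lactols into lactones under neutral conditions that leave the aryl methyl ethers and the C4 centre untouched, and both anomers converge on one lactone.

Step 3
Reactants: 5 (4R)-5,7-dimethoxy-4-propylchroman-2-one; 6 (E)-2-methylbut-2-enoyl chloride (tigloyl chloride)
Product: 7 (4R)-5,7-dimethoxy-8-[(E)-2-methylbut-2-enoyl]-4-propylchroman-2-one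
Conditions: AlCl3, CH2Cl2, −20 to 0 °C; cold dilute HCl work-up
Reagents that add atoms: none
Why: Friedel–Crafts acylation should go to C8, which is ortho to one methoxy group and para to the other and has the tied-back ring oxygen as its second neighbour, whereas C6 lies between two methoxy groups, one of them pressed towards it by the C4 substituent; the E geometry of the acyl group is kept and the ketone formed deactivates the ring against a second acylation.

Step 4
Reactants: 7 (4R)-5,7-dimethoxy-8-[(E)-2-methylbut-2-enoyl]-4-propylchroman-2-one
Product: 8 (4R)-7-hydroxy-5-methoxy-8-[(E)-2-methylbut-2-enoyl]-4-propylchroman-2-one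
Conditions: BCl3, CH2Cl2, −78 to 0 °C; then H2O
Reagents that add atoms: none
Why: BCl3 binds the ketone oxygen and the neighbouring C7 methoxy oxygen in a six-membered chelate and chloride removes only that methyl group (chelation-directed ortho demethylation), which leaves the C5 methoxy group para to the ketone and the lactone intact.

Step 5
Reactants: 8 (4R)-7-hydroxy-5-methoxy-8-[(E)-2-methylbut-2-enoyl]-4-propylchroman-2-one
Product: 10 (4R,8S,9S)-5-methoxy-8,9-dimethyl-4-propyl-3,4,8,9-tetrahydro-2H,10H-pyrano[2,3-f]chromene-2,10-dione, via cis-pyranone lactone 9 (not isolated)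
Conditions: quinidine (20 mol %), PhCl, rt; then MgI2, Et3N, CH2Cl2, rt
Reagents that add atoms: none
Why: Cinchona-alkaloid-catalysed intramolecular oxa-Michael addition (6-endo-trig) is known for 7-hydroxy-8-tigloylcoumarins, where quinine favours the 2R pyranone, so the pseudoenantiomer quinidine should deliver the phenoxide to the enone face that gives 8S, only O7 being free because the other flanking oxygen is locked in the lactone, and soft enolisation with MgI2/Et3N then epimerises C9 of the kinetic cis adduct to the diequatorial trans isomer without touching C8.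

Step 6
Reactants: 10 (4R,8S,9S)-5-methoxy-8,9-dimethyl-4-propyl-3,4,8,9-tetrahydro-2H,10H-pyrano[2,3-f]chromene-2,10-dione
Product: 11 prop-2-en-1-yl (3R)-3-[(2S,3S)-5-hydroxy-7-methoxy-2,3-dimethyl-4-oxochroman-6-yl]hexanoate
Conditions: allyl alcohol (solvent), p-TsOH·H2O (10 mol %), 50 °C; NaHCO3 before concentration
Reagents that add atoms: allyl alcohol (prop-2-en-1-ol), C=CCO
Why: Acid-catalysed alcoholysis (transesterification) of the aryl lactone is driven by the excess alcohol and by the hydrogen bond that the released O5–H forms to the C4 ketone, and the non-basic medium avoids retro-oxa-Michael opening of the pyranone, any equilibration at C3 leading to the trans isomer already present.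

Step 7
Reactants: 11 prop-2-en-1-yl (3R)-3-[(2S,3S)-5-hydroxy-7-methoxy-2,3-dimethyl-4-oxochroman-6-yl]hexanoate; 12 3-methylbut-2-en-1-ol
Product: 13 prop-2-en-1-yl (3R)-3-{(2S,3S)-7-methoxy-2,3-dimethyl-5-[(3-methylbut-2-en-1-yl)oxy]-4-oxochroman-6-yl}hexanoate
Conditions: PPh3, DIAD, THF, 0 °C to rt
Reagents that add atoms: none
Why: Mitsunobu etherification alkylates hydrogen-bonded o-acylphenols with a primary allylic alcohol under neutral conditions, so the chelated O5–H is prenylated without the base that would endanger the pyranone stereocentres.

Step 8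
Reactants: 13 prop-2-en-1-yl (3R)-3-{(2S,3S)-7-methoxy-2,3-dimethyl-5-[(3-methylbut-2-en-1-yl)oxy]-4-oxochroman-6-yl}hexanoate
Product: 15 prop-2-en-1-yl (3R)-3-[(2S,3S)-5-hydroxy-7-methoxy-2,3-dimethyl-8-(3-methylbut-2-en-1-yl)-4-oxochroman-6-yl]hexanoate, via ortho-dienone 14 (not isolated)
Conditions: Eu(fod)3 (europium tris(6,6,7,7,8,8,8-heptafluoro-2,2-dimethyloctane-3,5-dionate), 10 mol %), CHCl3, 60 °C
Reagents that add atoms: none
Why: In the ether chelated by europium through the C4 carbonyl and O5, a [3,3] Claisen shift places the allyl unit on the substituted ortho carbon C6, the dienone formed cannot enolise and passes the unit on by a [3,3] Cope shift to C8, the only unsubstituted ring carbon, where tautomerisation restores the phenol, and the double allylic inversion returns the linear 3-methylbut-2-enyl group (para-Claisen–Cope rearrangement, known for 5-O-prenyl chromanones).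

Step 9
Reactants: 15 prop-2-en-1-yl (3R)-3-[(2S,3S)-5-hydroxy-7-methoxy-2,3-dimethyl-8-(3-methylbut-2-en-1-yl)-4-oxochroman-6-yl]hexanoate
Product: 16 (3R)-3-[(2S,3S)-5-hydroxy-7-methoxy-2,3-dimethyl-8-(3-methylbut-2-en-1-yl)-4-oxochroman-6-yl]hexanoic acid
Conditions: Pd(PPh3)4 (5 mol %), N-methylaniline, THF, rt
Reagents that add atoms: none
Why: Palladium-catalysed allyl transfer to the weakly basic N-methylaniline (Tsuji–Trost deallylation) cleaves the allyl ester at room temperature without hydroxide, so the pyranone stereocentres and the prenyl group are not affected and the chelated phenol has no reason to relactonise.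

Compound list
1 | 3,5-dimethoxyphenol | COc1cc(O)cc(OC)c1 | starting material
2 | (E)-hex-2-enal | CCC/C=C/C=O | starting material
3 | (3R)-3-(2-hydroxy-4,6-dimethoxyphenyl)hexanal | CCC[C@H](CC=O)c1c(O)cc(OC)cc1OC | intermediate
4 | (4R)-5,7-dimethoxy-4-propylchroman-2-ol (both anomers) | CCC[C@@H]1CC(O)Oc2cc(OC)cc(OC)c21 | intermediate
5 | (4R)-5,7-dimethoxy-4-propylchroman-2-one | CCC[C@@H]1CC(=O)Oc2cc(OC)cc(OC)c21 | intermediate
6 | (E)-2-methylbut-2-enoyl chloride (tigloyl chloride) | C/C=C(\C)C(=O)Cl | starting material
7 | (4R)-5,7-dimethoxy-8-[(E)-2-methylbut-2-enoyl]-4-propylchroman-2-one | CCC[C@@H]1CC(=O)Oc2c(C(=O)/C(C)=C/C)c(OC)cc(OC)c21 | intermediate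
8 | (4R)-7-hydroxy-5-methoxy-8-[(E)-2-methylbut-2-enoyl]-4-propylchroman-2-one | CCC[C@@H]1CC(=O)Oc2c(C(=O)/C(C)=C/C)c(O)cc(OC)c21 | intermediate
9 | (4R,8S,9R)-5-methoxy-8,9-dimethyl-4-propyl-3,4,8,9-tetrahydro-2H,10H-pyrano[2,3-f]chromene-2,10-dione (cis-dimethyl) | CCC[C@@H]1CC(=O)Oc2c3c(cc(OC)c21)O[C@@H](C)[C@@H](C)C3=O | intermediate
10 | (4R,8S,9S)-5-methoxy-8,9-dimethyl-4-propyl-3,4,8,9-tetrahydro-2H,10H-pyrano[2,3-f]chromene-2,10-dione (trans-dimethyl; lactone ring O1–C4a, pyranone ring C6a–C10a) | CCC[C@@H]1CC(=O)Oc2c3c(cc(OC)c21)O[C@@H](C)[C@H](C)C3=O | intermediate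
11 | prop-2-en-1-yl (3R)-3-[(2S,3S)-5-hydroxy-7-methoxy-2,3-dimethyl-4-oxochroman-6-yl]hexanoate | CCC[C@H](CC(=O)OCC=C)c1c(O)c2c(cc1OC)O[C@@H](C)[C@H](C)C2=O | intermediate
12 | 3-methylbut-2-en-1-ol (prenol) | CC(C)=CCO | starting material
13 | prop-2-en-1-yl (3R)-3-{(2S,3S)-7-methoxy-2,3-dimethyl-5-[(3-methylbut-2-en-1-yl)oxy]-4-oxochroman-6-yl}hexanoate | CCC[C@H](CC(=O)OCC=C)c1c(OCC=C(C)C)c2c(cc1OC)O[C@@H](C)[C@H](C)C2=O | intermediate
14 | prop-2-en-1-yl (3R)-3-[(2S,3S)-7-methoxy-2,3-dimethyl-6-(2-methylbut-3-en-2-yl)-4,5-dioxo-3,4,5,6-tetrahydro-2H-chromen-6-yl]hexanoate (C6 epimers) | CCC[C@H](CC(=O)OCC=C)C1(C(C)(C)C=C)C(=O)C2=C(C=C1OC)O[C@@H](C)[C@H](C)C2=O | intermediate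
15 | prop-2-en-1-yl (3R)-3-[(2S,3S)-5-hydroxy-7-methoxy-2,3-dimethyl-8-(3-methylbut-2-en-1-yl)-4-oxochroman-6-yl]hexanoate | CCC[C@H](CC(=O)OCC=C)c1c(O)c2c(c(CC=C(C)C)c1OC)O[C@@H](C)[C@H](C)C2=O | intermediate
16 | (3R)-3-[(2S,3S)-5-hydroxy-7-methoxy-2,3-dimethyl-8-(3-methylbut-2-en-1-yl)-4-oxochroman-6-yl]hexanoic acid | CCC[C@H](CC(=O)O)c1c(O)c2c(c(CC=C(C)C)c1OC)O[C@@H](C)[C@H](C)C2=O | target

Total step count: 9
Longest linear sequence: 9 steps (1 and 2 to 16)

Steps most likely to fail

Step 5. The quinidine-bound phenoxide may add to the enone with poor facial selectivity, or the cis-to-trans equilibration may pass through ring opening and reclosure and so erode the C8 configuration. The fallback sets out from 8. Closure without a chiral catalyst (K2CO3, butan-2-one, rt) with equilibration gives the two trans-dimethyl diastereomers, 10 and (4R,8R,9R)-5-methoxy-8,9-dimethyl-4-propyl-3,4,8,9-tetrahydro-2H,10H-pyrano[2,3-f]chromene-2,10-dione F1. Because C4 is fixed these are diastereomers, and they are separated by preparative chromatography on a chiral stationary phase. The unwanted isomer is returned to the same base treatment, which re-equilibrates it through the open phenoxide. The fallback comes back to the route at 10.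

Step 8. The crowded aryl prenyl ether may ionise and lose its prenyl group instead of rearranging, and the etherification of the flanked, chelated phenol before it may stall. The fallback sets out from 11 and bypasses both steps by direct Friedel–Crafts prenylation with 2-methylbut-3-en-2-ol and BF3·OEt2 in dioxane at rt. C8 is the only free ring carbon, para to O5–H and ortho to two ether oxygens, and no hydroxyl sits next to it, so ring closure of the prenyl group to a chroman cannot occur. The fallback comes back to the route at 15 and makes no compound outside the list (F0).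

Step 1. The phenol may react in part through the carbon para to its hydroxyl, giving an open aldehyde, or the aliphatic enal may be added with insufficient face selectivity. The fallback sets out from 1. Pechmann condensation with ethyl 3-oxohexanoate (CH3SO3H, rt) gives 5,7-dimethoxy-4-propyl-2H-chromen-2-one F2. Copper hydride asymmetric conjugate reduction, known for 4-substituted coumarins (Cu(OAc)2, the DTBM-SEGPHOS enantiomer that delivers hydride to the face giving 4R, diethoxymethylsilane, t-BuOH, toluene), then sets the C4 centre; any lactol formed by over-reduction is treated as in step 2. The fallback comes back to the route at 5.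

Further compounds
F1 | step 5 | (4R,8R,9R)-5-methoxy-8,9-dimethyl-4-propyl-3,4,8,9-tetrahydro-2H,10H-pyrano[2,3-f]chromene-2,10-dione | CCC[C@@H]1CC(=O)Oc2c3c(cc(OC)c21)O[C@H](C)[C@@H](C)C3=O
F0 | step 8 | none | none
F2 | step 1 | 5,7-dimethoxy-4-propyl-2H-chromen-2-one | CCCC1=CC(=O)Oc2cc(OC)cc(OC)c12
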